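**Strategy.** The γ-lactone (O1, C2=O, C3–Me, C4–CO2H, C5–chain) is opened at O1–C2 and C5 is taken back to a ketone. C4 then lies between the C5 carbonyl and its own carboxyl carbon, so its hydrogen is acidic and the two C4 epimers interconvert, whereas C3, installed from methyl (S)-lactate, stays fixed. A ketoreductase reduces the C5 ketone of one C4 epimer only, which sets C4 and C5 in one operation, and the new hydroxyl closes the ring onto the C2 methyl ester. The precursor is a (3S)-2-acyl-3-methylsuccinate: tert-butyl ester on the C4 carboxyl, methyl ester at C2, distal ketone masked as a dioxolane.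

Key step: step 8

Remark: atoms carry the lactone numbering (O1, C2 carbonyl, C3 methyl, C4 carboxyl, C5 chain) also in open-chain compounds; the target is 3S,4S,5S (C3/C4 trans, C4/C5 cis), the structures used were checked against it and needed no correction, and the ketoreductase of step 8 is assumed to be picked by screening a commercial panel for the anti, 5S-selective enzyme.

**Step 1**
Reactants: 1 ω-pentadecalactone (oxacyclohexadecan-2-one)
Product: 2 15-hydroxy-N-methoxy-N-methylpentadecanamide
Conditions: MeNHOMe·HCl, i-PrMgCl, THF, −20 → 0 °C; aq. NH4Cl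
Reagents that add atoms: N,O-dimethylhydroxylamine hydrochloride, CNOC.Cl
Why: Aminolysis of the lactone by the chloromagnesium amide of N,O-dimethylhydroxylamine (Weinreb amide formation from an ester) should open the 16-membered ring cleanly, because the ω-alkoxide cannot re-close a macrocycle under these conditions.

**Step 2**
Reactants: 2 15-hydroxy-N-methoxy-N-methylpentadecanamide
Product: 4 16-hydroxyhexadecan-2-one, via magnesium hemiaminal chelate 3 (not isolated)
Conditions: MeMgBr (3 equiv), THF, 0 °C → rt; aq. NH4Cl
Reagents that add atoms: methylmagnesium bromide, C[Mg]Br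
Why: Weinreb ketone synthesis: once the hydroxyl is deprotonated, one methyl group adds to the amide and the chelated tetrahedral adduct 3 persists until the quench, so no tertiary alcohol should form.

**Step 3**
Reactants: 4 16-hydroxyhexadecan-2-one
Product: 5 14-(2-methyl-1,3-dioxolan-2-yl)tetradecan-1-ol
Conditions: HOCH2CH2OH (5 equiv), p-TsOH·H2O (cat.), PhMe, reflux, Dean–Stark; aq. NaHCO3
Reagents that add atoms: ethylene glycol, OCCO
Why: Acid-catalysed ketalisation with azeotropic removal of water should convert the methyl ketone into its 1,3-dioxolane, the cyclic ketal being favoured over any mixed ketal with the substrate's own primary alcohol when the glycol is in excess.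

**Step 4**
Reactants: 5 14-(2-methyl-1,3-dioxolan-2-yl)tetradecan-1-ol
Product: 6 14-(2-methyl-1,3-dioxolan-2-yl)tetradecanoic acid
Conditions: TEMPO (cat.), NaOCl (cat.), NaClO2, MeCN/phosphate buffer pH 6.7, 35 °C; extraction at pH 4–5, used promptly
Reagents that add atoms: sodium chlorite, [Na+].[O-]Cl=O
Why: TEMPO/chlorite oxidation of a primary alcohol to the carboxylic acid (oxoammonium oxidation to the aldehyde, then chlorite oxidation) runs near neutral pH, where the dioxolane is stable.

**Step 5**
Reactants: 6 14-(2-methyl-1,3-dioxolan-2-yl)tetradecanoic acid; 7 mono-tert-butyl malonate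
Product: 11 tert-butyl 16-(2-methyl-1,3-dioxolan-2-yl)-3-oxohexadecanoate, via acyl imidazolide 8 (not isolated), via chloromagnesium malonate enolate 9 (not isolated), via acylmalonic half-ester 10 (not isolated)
Conditions: 6, CDI, THF, rt; 7, i-PrMgCl (2 equiv per 7), THF, 0 °C → rt; combine, rt → 40 °C; cold 10% aq. citric acid
Reagents that add atoms: none
Why: Masamune–Brooks decarboxylative Claisen condensation: the imidazolide 8 acylates the magnesium enolate 9 at carbon and the β-keto acid 10 loses CO2 on mild acidification, a work-up too weak and too brief to hydrolyse the dioxolane.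

**Step 6**
Reactants: 12 methyl (S)-lactate
Product: 13 methyl (2S)-2-[(trifluoromethanesulfonyl)oxy]propanoate
Conditions: Tf2O, 2,6-lutidine, CH2Cl2, −78 → 0 °C; used without storage
Reagents that add atoms: triflic anhydride, O=S(=O)(OS(=O)(=O)C(F)(F)F)C(F)(F)F
Why: O-Sulfonylation of the secondary alcohol with triflic anhydride and a hindered pyridine base leaves the C–O bond untouched, so the S configuration is retained.

**Step 7**
Reactants: 11 tert-butyl 16-(2-methyl-1,3-dioxolan-2-yl)-3-oxohexadecanoate; 13 methyl (2S)-2-[(trifluoromethanesulfonyl)oxy]propanoate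
Product: 15 1-tert-butyl 4-methyl (2RS,3S)-3-methyl-2-[14-(2-methyl-1,3-dioxolan-2-yl)tetradecanoyl]butanedioate (both C4 epimers), via sodium enolate 14 (not isolated)
Conditions: NaH, THF, 0 °C; then 13, 0 °C → rt
Reagents that add atoms: none
Why: C-Alkylation of a β-keto ester sodium enolate by an α-triflyloxy ester is an SN2 displacement with inversion at the lactate carbon, which sets C3 as S (the descriptor stays S because the incoming carbon ranks below the ester carbon), while C4 forms as both epimers, which is harmless.

**Step 8**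
Reactants: 15 1-tert-butyl 4-methyl (2RS,3S)-3-methyl-2-[14-(2-methyl-1,3-dioxolan-2-yl)tetradecanoyl]butanedioate
Product: 17 tert-butyl (2S,3S,4S)-4-methyl-2-[13-(2-methyl-1,3-dioxolan-2-yl)tridecyl]-5-oxooxolane-3-carboxylate (lactone numbering 3S,4S,5S), via anti hydroxy diester 16 (not isolated)
Conditions: NADPH-dependent ketoreductase (anti-, 5S-selective, panel-selected), NADP+ (cat.), i-PrOH, phosphate buffer pH 7.0/DMSO (9:1), 30 °C; crude extract, PPTS (cat.), PhMe, 45 °C
Reagents that add atoms: none
Why: Enzymatic carbonyl reduction under dynamic kinetic resolution: the C4–H of 15, flanked by the C5 ketone and the tert-butyl ester carbonyl, should exchange through the enol in the buffer faster than hydride transfer, and the enzyme should accept only the 4S epimer and deliver hydride from NADPH to the Re face of C5, giving the anti hydroxy diester 16. The closest known reaction type is the ketoreductase or yeast reduction of α-alkyl β-keto esters with dynamic resolution, including 2-acylsuccinates whose γ-hydroxy esters lactonise in situ. The ring closes by 5-exo-trig attack of the C5 hydroxyl on the C2 methyl ester carbonyl with loss of methanol (brought to completion by the PPTS treatment), which forms the O1–C2 bond; the tert-butyl ester could only give a strained β-lactone and is left alone. C5 is controlled by the facial selectivity of the enzyme and C4 by its choice of substrate epimer, whereas C3, an ordinary ester α-carbon, does not epimerise at pH 7 and only makes any stray isomers diastereomeric and separable. The step needs chemoselectivity for the C5 ketone, secured by the dioxolane on the distal ketone, and the anti C4/C5 relation, secured by the choice of enzyme and then locked because C4 is no longer acidic enough to epimerise once C5 is a carbinol, so the less stable 4,5-cis lactone cannot drift to the trans isomer.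

**Step 9**
Reactants: 17 tert-butyl (2S,3S,4S)-4-methyl-2-[13-(2-methyl-1,3-dioxolan-2-yl)tridecyl]-5-oxooxolane-3-carboxylate
Product: 19 (2S,3S,4S)-4-methyl-5-oxo-2-(14-oxopentadecyl)oxolane-3-carboxylic acid (the target), via keto tert-butyl ester 18 (not isolated)
Conditions: TFA/CH2Cl2/H2O (10:10:1), 0 °C → rt
Reagents that add atoms: water, O
Why: Acidolysis: aqueous TFA hydrolyses the dioxolane to the methyl ketone and then cleaves the tert-butyl ester by the alkyl–oxygen pathway, conditions under which the lactone stays closed and neither C3 nor C4 enolises appreciably, so all three centres should be retained.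

**Compound list**

1 | ω-pentadecalactone (oxacyclohexadecan-2-one) | O=C1CCCCCCCCCCCCCCO1 | starting material
2 | 15-hydroxy-N-methoxy-N-methylpentadecanamide | CON(C)C(=O)CCCCCCCCCCCCCCO | intermediate
3 | bis(bromomagnesium) hemiaminal chelate from 2 and MeMgBr | CON(C)C(C)(O[Mg]Br)CCCCCCCCCCCCCCO[Mg]Br | intermediate
4 | 16-hydroxyhexadecan-2-one | CC(=O)CCCCCCCCCCCCCCO | intermediate
5 | 14-(2-methyl-1,3-dioxolan-2-yl)tetradecan-1-ol | CC1(CCCCCCCCCCCCCCO)OCCO1 | intermediate
6 | 14-(2-methyl-1,3-dioxolan-2-yl)tetradecanoic acid | CC1(CCCCCCCCCCCCCC(=O)O)OCCO1 | intermediate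
7 | mono-tert-butyl malonate | CC(C)(C)OC(=O)CC(=O)O | starting material
8 | 1-[14-(2-methyl-1,3-dioxolan-2-yl)tetradecanoyl]imidazole | CC1(CCCCCCCCCCCCCC(=O)n2ccnc2)OCCO1 | intermediate
9 | bis(chloromagnesium) enolate carboxylate of mono-tert-butyl malonate | CC(C)(C)OC(O[Mg]Cl)=CC(=O)O[Mg]Cl | intermediate
10 | 2-(tert-butoxycarbonyl)-16-(2-methyl-1,3-dioxolan-2-yl)-3-oxohexadecanoic acid (formed as its magnesium salt) | CC1(CCCCCCCCCCCCCC(=O)C(C(=O)O)C(=O)OC(C)(C)C)OCCO1 | intermediate
11 | tert-butyl 16-(2-methyl-1,3-dioxolan-2-yl)-3-oxohexadecanoate | CC1(CCCCCCCCCCCCCC(=O)CC(=O)OC(C)(C)C)OCCO1 | intermediate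
12 | methyl (S)-lactate | C[C@H](O)C(=O)OC | starting material
13 | methyl (2S)-2-[(trifluoromethanesulfonyl)oxy]propanoate | C[C@H](OS(=O)(=O)C(F)(F)F)C(=O)OC | intermediate
14 | sodium enolate of 11 | CC1(CCCCCCCCCCCCCC([O-])=CC(=O)OC(C)(C)C)OCCO1.[Na+] | intermediate
15 | 1-tert-butyl 4-methyl (2RS,3S)-3-methyl-2-[14-(2-methyl-1,3-dioxolan-2-yl)tetradecanoyl]butanedioate | CC1(CCCCCCCCCCCCCC(=O)C(C(=O)OC(C)(C)C)[C@H](C)C(=O)OC)OCCO1 | intermediate
16 | 1-tert-butyl 4-methyl (2S,3S)-2-[(1S)-1-hydroxy-14-(2-methyl-1,3-dioxolan-2-yl)tetradecyl]-3-methylbutanedioate | CC1(CCCCCCCCCCCCC[C@H](O)[C@@H](C(=O)OC(C)(C)C)[C@H](C)C(=O)OC)OCCO1 | intermediate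
17 | tert-butyl (2S,3S,4S)-4-methyl-2-[13-(2-methyl-1,3-dioxolan-2-yl)tridecyl]-5-oxooxolane-3-carboxylate | CC1(CCCCCCCCCCCCC[C@@H]2OC(=O)[C@@H](C)[C@@H]2C(=O)OC(C)(C)C)OCCO1 | intermediate
18 | tert-butyl (2S,3S,4S)-4-methyl-5-oxo-2-(14-oxopentadecyl)oxolane-3-carboxylate | CC(=O)CCCCCCCCCCCCC[C@@H]1OC(=O)[C@@H](C)[C@@H]1C(=O)OC(C)(C)C | intermediate
19 | (2S,3S,4S)-4-methyl-5-oxo-2-(14-oxopentadecyl)oxolane-3-carboxylic acid | CC(=O)CCCCCCCCCCCCC[C@@H]1OC(=O)[C@@H](C)[C@@H]1C(=O)O | target

**Step count and risks**

Total step count: 9. Longest linear sequence: 8 steps (1–5, 7, 8, 9, from ω-pentadecalactone); step 6 is a one-step branch.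

Most likely to fail, riskiest first:

Step 8. The resolution may not be fully dynamic if C4 exchange is slower than reduction for this hindered, poorly soluble substrate. The enzyme may also accept both C4 epimers or add hydride to both faces of C5, and ring closure may stall. The fallback sets C5 and C4 in two separate events, the first catalyst-controlled and the second substrate-controlled. It sets out from 11: hydrogenation over a Ru–(S)-BINAP dihalide catalyst (H2, EtOH, 50 °C; Noyori β-keto ester hydrogenation) should give tert-butyl (3S)-3-hydroxy-16-(2-methyl-1,3-dioxolan-2-yl)hexadecanoate F1. Double deprotonation (LDA, 2.2 equiv, THF, −78 → −20 °C) gives the dilithium alkoxide enolate F2. This is alkylated by 13 (Fráter–Seebach alkylation) on the enolate face anti to the chain of the chelate, with inversion at the lactate carbon. The lithium alkoxide of 16 formed in this way closes onto the methyl ester, and the route is rejoined at 17.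

Step 7. The ambident enolate may alkylate on oxygen, the base may eliminate triflic acid from 13 to give methyl acrylate, and the lactate carbon may partly lose its configuration. The fallback forms the C3–C4 bond on a malonate, a softer and well-tried nucleophile for lactate triflates, and brings in the acyl group afterwards. It sets out from 13 and comes back at 15. Commercial benzyl tert-butyl malonate is deprotonated (NaH, THF, 0 °C) and alkylated with 13 to give 1-benzyl 1-tert-butyl 2-methyl (2S)-propane-1,1,2-tricarboxylate F3. Hydrogenolysis (H2, Pd/C, EtOAc) gives (3S)-2-(tert-butoxycarbonyl)-4-methoxy-3-methyl-4-oxobutanoic acid F4. Its magnesium enolate (MgCl2, Et3N, THF/MeCN) is acylated by the imidazolide 8 to 2-(tert-butoxycarbonyl)-2-[(2S)-1-methoxy-1-oxopropan-2-yl]-16-(2-methyl-1,3-dioxolan-2-yl)-3-oxohexadecanoic acid F5, which loses CO2 on mild acidic work-up to give 15.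

Step 5. C-Acylation or decarboxylation may be incomplete, and the dioxolane may be lost during the acidic work-up that the decarboxylation needs. The fallback uses an acylketene precursor, which needs no acid. It sets out from 6 and comes back at 11. Acid 6 is condensed with Meldrum's acid (DCC, DMAP, CH2Cl2, 0 °C → rt) to give 5-[1-hydroxy-14-(2-methyl-1,3-dioxolan-2-yl)tetradecylidene]-2,2-dimethyl-1,3-dioxane-4,6-dione F6. Heating F6 with t-BuOH in toluene (85 °C) opens the dioxanedione with loss of acetone and CO2 and gives 11.

**Further compounds**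

F1 | step 8 | tert-butyl (3S)-3-hydroxy-16-(2-methyl-1,3-dioxolan-2-yl)hexadecanoate | CC1(CCCCCCCCCCCCC[C@H](O)CC(=O)OC(C)(C)C)OCCO1
F2 | step 8 | dilithium alkoxide enolate of F1 | CC1(CCCCCCCCCCCCC[C@H]([O-])C=C([O-])OC(C)(C)C)OCCO1.[Li+].[Li+]
F3 | step 7 | 1-benzyl 1-tert-butyl 2-methyl (2S)-propane-1,1,2-tricarboxylate | O=C(OCc1ccccc1)C(C(=O)OC(C)(C)C)[C@H](C)C(=O)OC
F4 | step 7 | (3S)-2-(tert-butoxycarbonyl)-4-methoxy-3-methyl-4-oxobutanoic acid | O=C(O)C(C(=O)OC(C)(C)C)[C@H](C)C(=O)OC
F5 | step 7 | 2-(tert-butoxycarbonyl)-2-[(2S)-1-methoxy-1-oxopropan-2-yl]-16-(2-methyl-1,3-dioxolan-2-yl)-3-oxohexadecanoic acid | CC1(CCCCCCCCCCCCCC(=O)C(C(=O)O)(C(=O)OC(C)(C)C)[C@H](C)C(=O)OC)OCCO1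
F6 | step 5 | 5-[1-hydroxy-14-(2-methyl-1,3-dioxolan-2-yl)tetradecylidene]-2,2-dimethyl-1,3-dioxane-4,6-dione | CC1(CCCCCCCCCCCCCC(O)=C2C(=O)OC(C)(C)OC2=O)OCCO1
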